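Start from the delta run: by 0.500 min it had lost 62.6% of its substrate but held 18.8% of target. Follow one molecule of substrate and ask what its chance of becoming target is.

| flask | substrate | first nucleophile | second nucleophile | protic impurity | remark | time |
|---|---|---|---|---|---|---|
| delta | 0.10 M | 0.36 M | 1 M | 0.010 M | run made earlier |  |
| zeta | 0.40 M | 0.36 M | 1 M | 0.010 M | run made earlier |  |
| beta | 0.20 M | 0.72 M | 1 M | 0.010 M | run made earlier |  |
| flask | 0.20 M | 0.360 M | 1.00 M | 0.0100 M |  | 40 min |

- delta (time / min: target / %, substrate / %): 0.500: 18.8, 37.4; 1.50: 24.3, 5.8; 5.00: 14.7, 0.5; 15.0: 4.6, 0.2; 50.0: 2.4, 0.1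
- zeta (time / min: target / %, substrate / %): 0.500: 17.7, 37.0; 1.50: 23.1, 6.0; 5.00: 14.1, 0; 15.0: 3.9, 0; 50.0: 2.2, 0.1
- beta (time / min: target / %, substrate / %): 0.500: 27.2, 37.3; 1.50: 37.5, 5.2; 5.00: 21.4, 0; 15.0: 6.2, 0.1; 50.0: 3.6, 0.9

(scatter of a reading: 0.5 percentage points)

- the numbers in the tables scatter by 0.5 percentage points (one standard deviation)

1. when, up to 40 min, the flask holds most target
2. the amount of target, in percent of the substrate charged, at that time
3. the first time at which target reaches 7.2%, in the same percent, in min

1. Take the main step by itself. Substrate goes first order with rate constant k, read from delta as 1.90 min⁻¹. At 1.50 min, zeta and beta still hold 6.0% and 5.2% against delta's 5.8%, so this behaves as the rate-limiting step. If every molecule became target, target would climb towards 100%.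

2. Add the fork. Divide target by substrate lost at 0.500 min: delta gives 30.0%, zeta 28.1%, and beta, with 0.72 M of first nucleophile, 43.4%. So the substrate charge barely moves this share, while first nucleophile raises it by a factor of 1.45. Write the share as S = B/(B + W), with B the first nucleophile. Here W is the competition at the fork, the concentration of first nucleophile at which target's chance equals that of the other exits together, 0.889 M as the mean of delta and beta. It holds second nucleophile fixed at 1.00 M. For the flask, S = 28.8%, and that replaces the ceiling of 100%.

3. Add the loss of target. Measured above its last reading, target in delta falls with rate constant λ, read as 0.172 min⁻¹. This is slower than k, so I reckon a peak in the flask at time t = ln(k/λ)/(k − λ) = 1.39 min. Its height is S·exp(−λt) = 22.7%. From S(1 − exp(−kt)), I reckon that target in the flask reaches 7.2% at about 0.151 min.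

4. The forecast gives 24% at 1.4 min and 0.14 min for the level, on the grounds of “a rate-limiting step followed by partitioning to target”. My height lies lower and my first time later.

The flask gives 24.0% at 1.32 min, and reaches the level at 0.135 min, so the forecast held.

    substrate → intermediate (k = 0.0329 s⁻¹)
    intermediate → solvolysis product (k = 4.50 s⁻¹)
    intermediate → side product (k = 0.0148 s⁻¹)
    target ⇌ isomer of the product (K = 12.8, k = 0.00303 s⁻¹)
    second nucleophile + protic impurity → quenched reagent (k = 0.0623 L mol⁻¹ s⁻¹)
    first nucleophile + intermediate → target (k = 31.1 L mol⁻¹ s⁻¹)
    second nucleophile + intermediate → other capture product (k = 20.0 L mol⁻¹ s⁻¹)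

Now use W on the neighbouring flask, the same recipe with 0.22 M of first nucleophile, or 1.10 equiv of it to substrate. Its share comes to 19.8% against 28.8% in the flask. Scaling the flask's 24.0% by that ratio gives a reckoned peak of 16.5% for the neighbour. The neighbouring flask peaks at 16.6%.

(The numbers in the tables stem from a simulated flask with constants of no real substance; scatter was added.)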